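**Strategy.** The ten-membered carbocycle (C1–C10) is not closed directly. An eleven-membered thiacycle is made by intramolecular S-alkylation (C4 thiolate onto C3), oxidised to the sulfone and contracted by a Ramberg–Bäcklund reaction. Loss of SO2 from the C3–S–C4 bridge creates the C3–C4 bond, the ring-cis (Z) trisubstituted C3=C4 alkene and the carbocycle in one operation. The step exploits the fact that C3=C4 lies in a medium ring, where only the cis-fused episulfone, and hence the Z alkene, is accessible. The precursor is the cyclic sulfone carrying the Z C1=C10 alkene, C2 and C12 PMB ethers, a C5/C6 acetonide and a C8 TBS ether.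

Key step: step 22

Remark: germacrane locants (C1–C15) are used for all intermediates; aldehyde 8 is taken as commercially available (distilled before use); C4 of sulfone 32 becomes trigonal in step 22 and is carried as the epimer that Felkin–Anh methylation and SN2 inversion deliver.

Step 1
Reactants: 1 3-chloro-2-(chloromethyl)prop-1-ene
Product: 2 2-(chloromethyl)allyl 4-methoxybenzyl ether
Conditions: NaH, 4-MeOC6H4CH2OH, THF, 0 °C; then 1 (3 equiv), Bu4NI (cat.), rt
Reagents that add atoms: 4-methoxybenzyl alcohol, COc1ccc(CO)cc1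
Why: Williamson etherification in which the alkoxide displaces one allylic chloride by SN2, the excess of the symmetric dichloride keeping double substitution low.

Step 2
Reactants: 2 2-(chloromethyl)allyl 4-methoxybenzyl ether
Product: 4 3-{[(4-methoxybenzyl)oxy]methyl}but-3-enoic acid, via allylmagnesium chloride 3 (not isolated)
Conditions: Mg, THF, 0 °C (slow addition); CO2, −20 °C; aq. HCl
Reagents that add atoms: carbon dioxide, O=C=O
Why: Grignard formation and carboxylation; the 2-substituted allyl reagent is symmetric, so either terminus gives the same β,γ-unsaturated acid, which carries C8, C7 and C11–C13.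

Step 3
Reactants: 4 3-{[(4-methoxybenzyl)oxy]methyl}but-3-enoic acid; 5 (S)-4-benzyl-1,3-oxazolidin-2-one
Product: 7 (S)-4-benzyl-3-(3-{[(4-methoxybenzyl)oxy]methyl}but-3-enoyl)-1,3-oxazolidin-2-one, via mixed pivalic anhydride 6 (not isolated)
Conditions: t-BuCOCl, Et3N, THF, −20 °C; then 5, LiCl, −20 °C → rt
Reagents that add atoms: none
Why: N-acylation of the oxazolidinone through a mixed anhydride (LiCl-assisted), which needs no strong base and should therefore leave the 1,1-disubstituted alkene out of conjugation.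

Step 4
Reactants: 7 N-acyl oxazolidinone; 8 (S)-2,2-dimethyl-1,3-dioxolane-4-carbaldehyde
Product: 10 syn aldol adduct (C6 carbinol; C7 bearing the 2-propenyl unit), via boron dienolate 9 (not isolated)
Conditions: Bu2BOTf, i-Pr2NEt, CH2Cl2, −78 → 0 °C; then 8, −78 → 0 °C; H2O2, MeOH, pH 7 buffer
Reagents that add atoms: none
Why: Evans syn aldol reaction: the Z boron dienolate reacts at its α-carbon (C7) through a closed Zimmerman–Traxler transition state on the face away from the benzyl group, so the (S)-auxiliary sets C7 and C6 (6,7-syn, O6 syn to O5) and should override the weaker Felkin–Anh bias of the aldehyde, whose own centre becomes C5.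

Step 5
Reactants: 10 syn aldol adduct
Product: 11 Weinreb amide (C8)
Conditions: AlMe3, MeNHOMe·HCl, CH2Cl2, −20 → 0 °C
Reagents that add atoms: N,O-dimethylhydroxylamine hydrochloride, CNOC.Cl
Why: Weinreb transamidation with the aluminium amide, assisted by the free C6 hydroxyl, should release the auxiliary without epimerising C7.

Step 6
Reactants: 11 Weinreb amide
Product: 12 α-chloromethyl ketone (C8 ketone; C9 chloride)
Conditions: ICH2Cl, MeLi·LiBr (3 equiv), THF, −78 °C; AcOH quench
Reagents that add atoms: chloroiodomethane, ClCI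
Why: Acyl substitution of a Weinreb amide by the chloromethyllithium carbenoid: the chelated tetrahedral adduct collapses only on work-up, so the ketone is not over-added, and one extra equivalent of MeLi covers the free hydroxyl.

Step 7
Reactants: 12 α-chloromethyl ketone
Product: 14 1,3-syn diol chlorohydrin, via boron chelate 13 (not isolated)
Conditions: Et2BOMe, THF–MeOH, −78 °C; NaBH4; MeOH co-evaporation
Reagents that add atoms: none
Why: Narasaka–Prasad reduction: external hydride attacks the six-membered diethylboron chelate of the β-hydroxy ketone to give the 1,3-syn diol, so the C6 hydroxyl sets C8, and the low temperature should protect the epimerisable C7.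

Step 8
Reactants: 14 1,3-syn diol chlorohydrin
Product: 15 epoxy alcohol (C8/C9 epoxide; free C6 hydroxyl)
Conditions: K2CO3, MeOH, 0 °C
Reagents that add atoms: none
Why: Intramolecular Williamson reaction (3-exo-tet) of the chlorohydrin gives the terminal epoxide with retention at C8, which at 0 °C should be faster than five-membered ether formation from the C6 hydroxyl.

Step 9
Reactants: 15 epoxy alcohol
Product: 16 epoxide C6 triethylsilyl ether
Conditions: Et3SiCl, imidazole, DMAP (cat.), DMF, 0 °C → rt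
Reagents that add atoms: chlorotriethylsilane, CC[Si](Cl)(CC)CC
Why: Silyl ether formation masks the C6 hydroxyl so that it can neither quench the organolithium nor open the epoxide in step 14.

Step 10
Reactants: 17 (R)-3-chloropropane-1,2-diol
Product: 18 (4R)-4-(chloromethyl)-2-(4-methoxyphenyl)-1,3-dioxolane
Conditions: 4-MeOC6H4CH(OMe)2, CSA (cat.), CH2Cl2, rt
Reagents that add atoms: 4-methoxybenzaldehyde dimethyl acetal, COc1ccc(cc1)C(OC)OC
Why: Acid-catalysed transacetalisation converts the 1,2-diol into its 4-methoxybenzylidene acetal.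

Step 11
Reactants: 18 4-methoxybenzylidene acetal
Product: 19 (R)-3-chloro-2-[(4-methoxybenzyl)oxy]propan-1-ol
Conditions: i-Bu2AlH, CH2Cl2, −78 → 0 °C
Reagents that add atoms: none
Why: Reductive acetal opening: aluminium binds the less hindered primary oxygen and hydride goes to the acetal carbon, leaving the PMB group on the secondary oxygen (C2).

Step 12
Reactants: 19 (R)-3-chloro-2-[(4-methoxybenzyl)oxy]propan-1-ol
Product: 20 (R)-3-chloro-2-[(4-methoxybenzyl)oxy]propanal
Conditions: TEMPO (cat.), PhI(OAc)2, CH2Cl2, rt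
Reagents that add atoms: none
Why: TEMPO-catalysed oxidation of the primary alcohol under non-basic conditions, which should neither eliminate the β-chloride nor racemise the α-centre.

Step 13
Reactants: 20 (R)-3-chloro-2-[(4-methoxybenzyl)oxy]propanal
Product: 21 (2R,3Z)-1-chloro-4-iodo-2-[(4-methoxybenzyl)oxy]pent-3-ene
Conditions: EtPPh3I, n-BuLi, THF, 0 °C; I2, −78 °C; NaN(SiMe3)2, −78 °C; then 20, −78 → −20 °C
Reagents that add atoms: ethyltriphenylphosphonium iodide, CC[P+](c1ccccc1)(c1ccccc1)c1ccccc1.[I-]; iodine, II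
Why: Stork–Zhao-type Wittig olefination with the α-iodo ylide, which under kinetic control at low temperature gives the Z trisubstituted vinyl iodide (iodine cis to C2) and thereby fixes the C1=C10 geometry.

Step 14
Reactants: 21 Z vinyl iodide (1.5 equiv); 16 epoxide C6 triethylsilyl ether
Product: 23 C8 homoallylic alcohol (C3–C10 joined to C4–C9), via alkenyllithium 22 (not isolated)
Conditions: t-BuLi, Et2O, −78 °C; then 16, BF3·OEt2, −78 °C
Reagents that add atoms: none
Why: Iodine–lithium exchange with retention of alkene geometry, then BF3-promoted SN2 opening of the terminal epoxide at C9, forms the C9–C10 bond and frees the C8 hydroxyl, the primary chloride being inert at −78 °C.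

Step 15
Reactants: 23 C8 homoallylic alcohol
Product: 24 C8 tert-butyldimethylsilyl ether
Conditions: t-BuMe2SiOTf, 2,6-lutidine, CH2Cl2, −78 → 0 °C
Reagents that add atoms: tert-butyldimethylsilyl trifluoromethanesulfonate, CC(C)(C)[Si](C)(C)OS(=O)(=O)C(F)(F)F
Why: Silylation of the hindered secondary alcohol with the silyl triflate, which leaves the more labile C6 triethylsilyl ether in place for the next step.

Step 16
Reactants: 24 C8 tert-butyldimethylsilyl ether
Product: 26 primary C4 alcohol with C5/C6 acetonide, via C6 alcohol 25 (not isolated)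
Conditions: CSA (cat.), MeOH (5 equiv), acetone, rt
Reagents that add atoms: none
Why: Acid-catalysed silyl ether methanolysis and acetonide migration: the freed C6 hydroxyl captures the ring-opened isopropylidene oxocarbenium ion, and the trans-4,5-disubstituted dioxolane (C5/C6) with a free primary alcohol should be the thermodynamic product.

Step 17
Reactants: 26 primary C4 alcohol
Product: 27 C4 aldehyde
Conditions: TEMPO (cat.), PhI(OAc)2, CH2Cl2, rt
Reagents that add atoms: none
Why: TEMPO-catalysed oxidation of the only free (primary) alcohol to the aldehyde without touching alkenes, ethers or the chloride.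

Step 18
Reactants: 27 C4 aldehyde
Product: 28 C4 secondary carbinol (4,5-anti)
Conditions: MeMgBr, THF, −78 °C
Reagents that add atoms: methylmagnesium bromide, C[Mg]Br
Why: Grignard addition brings in C15; Felkin–Anh (Cornforth) control by the C5 oxygen should favour the 4,5-anti carbinol, and the other C4 epimer would converge because C4 becomes trigonal in step 22.

Step 19
Reactants: 28 C4 secondary carbinol
Product: 29 C4 thioacetate
Conditions: PPh3, DIAD, AcSH, THF, 0 °C → rt
Reagents that add atoms: thioacetic acid, CC(=O)S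
Why: Mitsunobu reaction with thioacetic acid replaces the only free hydroxyl by sulfur with inversion at C4.

Step 20
Reactants: 29 C4 thioacetate
Product: 31 eleven-membered cyclic sulfide (S between C3 and C4), via thiol 30 (not isolated)
Conditions: Cs2CO3, Bu4NI (cat.), degassed MeOH–DMF, 60 °C, slow addition (about 1 mM)
Reagents that add atoms: none
Why: Thioacetate methanolysis followed by intramolecular SN2 S-alkylation at the primary C3 chloride; high dilution, the soft caesium thiolate and iodide catalysis should favour ring closure over oligomerisation.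

Step 21
Reactants: 31 eleven-membered cyclic sulfide
Product: 32 eleven-membered cyclic sulfone
Conditions: (NH4)6Mo7O24·4H2O (cat.), H2O2, EtOH, 0 °C → rt
Reagents that add atoms: hydrogen peroxide, OO
Why: Molybdate-catalysed peroxide oxidation of sulfide to sulfone, chemoselective over the electron-rich alkenes and the PMB ethers.

Step 22
Reactants: 32 eleven-membered cyclic sulfone
Product: 35 protected ten-membered triene (C2 and C12 PMB ethers; C5/C6 acetonide; C8 TBS ether), via α-bromo sulfone 33 (not isolated), via episulfone 34 (not isolated)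
Conditions: CBr2F2, KOH/Al2O3, t-BuOH–CH2Cl2, 0 °C → rt
Reagents that add atoms: none
Why: Ramberg–Bäcklund reaction with in-situ halogenation: the base deprotonates the more acidic C3 methylene, the carbanion is brominated by CBr2F2, and deprotonation at C4 with intramolecular displacement of bromide (1,3-elimination) gives the episulfone, which loses SO2 in a cheletropic step. The closest known reactions are the contraction of medium- and large-ring sulfones to cycloalkenes and the conversion of β-alkoxy sulfones into alkenes under the same conditions. The ten-membered carbocycle is closed by ring contraction of the eleven-membered sulfone, the C3–C4 bond being made in the 3-exo-tet closure to the episulfone. No stereocentre is created, the C4 centre is erased, and the alkene geometry is set by the ring, which can only hold the cis-fused episulfone and therefore gives the Z (ring-cis) C3=C4 alkene. The step also needs extrusion to win over β-elimination of the C2 and C5 oxygens; these are an ether and an acetal oxygen, both poor leaving groups, and the silyl ether, PMB ethers and alkenes should tolerate the heterogeneous base.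

Step 23
Reactants: 35 protected ten-membered triene
Product: 36 C8 alcohol
Conditions: Bu4NF, THF, rt
Reagents that add atoms: none
Why: Fluoride-mediated cleavage of the only silyl ether.

Step 24
Reactants: 36 C8 alcohol; 37 tiglic acid
Product: 39 C8 tiglate, via mixed anhydride 38 (not isolated)
Conditions: 37, 2,4,6-Cl3C6H2COCl, Et3N, THF, rt; then 36, DMAP, toluene, rt → 40 °C
Reagents that add atoms: none
Why: Yamaguchi esterification of the hindered secondary alcohol through the mixed anhydride; the E geometry of the tiglate is the stable one and should be kept.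

Step 25
Reactants: 39 C8 tiglate
Product: 40 C2/C12 diol
Conditions: DDQ, CH2Cl2–pH 7 buffer, 0 °C
Reagents that add atoms: none
Why: Oxidative cleavage of both PMB ethers by DDQ (hydride abstraction, then hydrolysis of the oxocarbenium ions); any onward oxidation of the doubly allylic C2 carbinol only anticipates step 26.

Step 26
Reactants: 40 C2/C12 diol
Product: 41 C2 ketone C12 aldehyde
Conditions: MnO2, CH2Cl2, rt
Reagents that add atoms: none
Why: MnO2 oxidation of allylic alcohols: the doubly allylic C2 carbinol gives the cross-conjugated dienone and the primary C12 alcohol the enal, while C5 and C6 stay masked in the acetonide.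

Step 27
Reactants: 41 C2 ketone C12 aldehyde
Product: 42 C2 ketone C12 carboxylic acid
Conditions: NaClO2, NaH2PO4, 2-methyl-2-butene, t-BuOH–H2O, 0 °C → rt
Reagents that add atoms: sodium chlorite, [Na+].[O-]Cl=O
Why: Pinnick oxidation of the enal to the acrylic acid, with 2-methyl-2-butene scavenging hypochlorite so that the alkenes are spared.

Step 28
Reactants: 42 C2 ketone C12 carboxylic acid
Product: 44 target CNP0230565.1, via dihydroxy acid 43 (not isolated)
Conditions: CF3CO2H–H2O, CH2Cl2, 0 °C → rt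
Reagents that add atoms: none
Why: Acid hydrolysis of the acetonide followed by lactonisation of the γ-hydroxy acid: the C6 hydroxyl should close the five-membered α-methylene lactone in preference to the six-membered ring available to the C5 hydroxyl, which stays free.

**Compound list**

1 | 3-chloro-2-(chloromethyl)prop-1-ene | C=C(CCl)CCl | starting material
2 | 1-({[2-(chloromethyl)prop-2-en-1-yl]oxy}methyl)-4-methoxybenzene | C=C(CCl)COCc1ccc(OC)cc1 | intermediate
3 | {2-[(4-methoxybenzyloxy)methyl]prop-2-en-1-yl}magnesium chloride | C=C(C[Mg]Cl)COCc1ccc(OC)cc1 | intermediate (not isolated)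
4 | 3-{[(4-methoxybenzyl)oxy]methyl}but-3-enoic acid | C=C(CC(=O)O)COCc1ccc(OC)cc1 | intermediate
5 | (S)-4-benzyl-1,3-oxazolidin-2-one | O=C1OC[C@H](Cc2ccccc2)N1 | starting material
6 | mixed anhydride of 4 with pivalic acid | C=C(CC(=O)OC(=O)C(C)(C)C)COCc1ccc(OC)cc1 | intermediate (not isolated)
7 | (S)-4-benzyl-3-(3-{[(4-methoxybenzyl)oxy]methyl}but-3-enoyl)-1,3-oxazolidin-2-one | C=C(CC(=O)N1[C@@H](Cc2ccccc2)COC1=O)COCc1ccc(OC)cc1 | intermediate
8 | (S)-2,2-dimethyl-1,3-dioxolane-4-carbaldehyde ((S)-glyceraldehyde acetonide; supplies C4–C6) | O=C[C@@H]1COC(C)(C)O1 | starting material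
9 | Z dibutylboron dienolate of 7 | C=C(COCc1ccc(OC)cc1)/C=C(\OB(CCCC)CCCC)N1[C@@H](Cc2ccccc2)COC1=O | intermediate (not isolated)
10 | (S)-4-benzyl-3-[(2S,3S)-3-[(4S)-2,2-dimethyl-1,3-dioxolan-4-yl]-3-hydroxy-2-(3-[(4-methoxybenzyl)oxy]prop-1-en-2-yl)propanoyl]-1,3-oxazolidin-2-one | O=C1OC[C@H](Cc2ccccc2)N1C(=O)[C@@H](C(=C)COCc1ccc(OC)cc1)[C@H](O)[C@@H]1COC(C)(C)O1 | intermediate
11 | (2S,3S)-3-[(4S)-2,2-dimethyl-1,3-dioxolan-4-yl]-3-hydroxy-N-methoxy-2-(3-[(4-methoxybenzyl)oxy]prop-1-en-2-yl)-N-methylpropanamide | CON(C)C(=O)[C@@H](C(=C)COCc1ccc(OC)cc1)[C@H](O)[C@@H]1COC(C)(C)O1 | intermediate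
12 | (3S,4S)-1-chloro-4-[(4S)-2,2-dimethyl-1,3-dioxolan-4-yl]-4-hydroxy-3-(3-[(4-methoxybenzyl)oxy]prop-1-en-2-yl)butan-2-one | ClCC(=O)[C@@H](C(=C)COCc1ccc(OC)cc1)[C@H](O)[C@@H]1COC(C)(C)O1 | intermediate
13 | O-diethylboryl chelate of 12 | ClCC(=O)[C@@H](C(=C)COCc1ccc(OC)cc1)[C@H](OB(CC)CC)[C@@H]1COC(C)(C)O1 | intermediate (not isolated)
14 | (2R,3S,4S)-1-chloro-4-[(4S)-2,2-dimethyl-1,3-dioxolan-4-yl]-3-(3-[(4-methoxybenzyl)oxy]prop-1-en-2-yl)butane-2,4-diol | ClC[C@H](O)[C@@H](C(=C)COCc1ccc(OC)cc1)[C@H](O)[C@@H]1COC(C)(C)O1 | intermediate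
15 | (1S,2S)-1-[(4S)-2,2-dimethyl-1,3-dioxolan-4-yl]-3-{[(4-methoxybenzyl)oxy]methyl}-2-[(2R)-oxiran-2-yl]but-3-en-1-ol | C1O[C@@H]1[C@@H](C(=C)COCc1ccc(OC)cc1)[C@H](O)[C@@H]1COC(C)(C)O1 | intermediate
16 | triethylsilyl ether of 15 (C6 OTES; C8/C9 epoxide; C4/C5 acetonide) | C1O[C@@H]1[C@@H](C(=C)COCc1ccc(OC)cc1)[C@H](O[Si](CC)(CC)CC)[C@@H]1COC(C)(C)O1 | intermediate
17 | (R)-3-chloropropane-1,2-diol | OC[C@@H](O)CCl | starting material
18 | (4R)-4-(chloromethyl)-2-(4-methoxyphenyl)-1,3-dioxolane (both acetal epimers) | COc1ccc(cc1)C1OC[C@H](CCl)O1 | intermediate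
19 | (R)-3-chloro-2-[(4-methoxybenzyl)oxy]propan-1-ol | OC[C@@H](OCc1ccc(OC)cc1)CCl | intermediate
20 | (R)-3-chloro-2-[(4-methoxybenzyl)oxy]propanal | O=C[C@@H](OCc1ccc(OC)cc1)CCl | intermediate
21 | (2R,3Z)-1-chloro-4-iodo-2-[(4-methoxybenzyl)oxy]pent-3-ene (C3, C2, C1, C10, C14) | I/C(C)=C\[C@@H](OCc1ccc(OC)cc1)CCl | intermediate
22 | Z alkenyllithium from 21 | [Li]/C(C)=C\[C@@H](OCc1ccc(OC)cc1)CCl | intermediate (not isolated)
23 | open-chain C8 alcohol: C3 chloride, C2 OPMB (R), Z C1=C10, C6 OTES, C4/C5 acetonide, C12 OPMB; O5, O6, C11 and O8 all syn along C4–C9 as in the target | C1OC(C)(C)O[C@@H]1[C@@H](O[Si](CC)(CC)CC)[C@H](C(=C)COCc1ccc(OC)cc1)[C@@H](O)C/C(C)=C\[C@@H](OCc1ccc(OC)cc1)CCl | intermediate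
24 | C8 tert-butyldimethylsilyl ether of 23 | C1OC(C)(C)O[C@@H]1[C@@H](O[Si](CC)(CC)CC)[C@H](C(=C)COCc1ccc(OC)cc1)[C@@H](O[Si](C)(C)C(C)(C)C)C/C(C)=C\[C@@H](OCc1ccc(OC)cc1)CCl | intermediate
25 | C6 alcohol from 24 (TES removed; acetonide still on C4/C5) | C1OC(C)(C)O[C@@H]1[C@@H](O)[C@H](C(=C)COCc1ccc(OC)cc1)[C@@H](O[Si](C)(C)C(C)(C)C)C/C(C)=C\[C@@H](OCc1ccc(OC)cc1)CCl | intermediate (not isolated)
26 | primary C4 alcohol with trans C5/C6 acetonide, C8 OTBS, C2 and C12 OPMB, C3 chloride | OC[C@@H]1OC(C)(C)O[C@H]1[C@H](C(=C)COCc1ccc(OC)cc1)[C@@H](O[Si](C)(C)C(C)(C)C)C/C(C)=C\[C@@H](OCc1ccc(OC)cc1)CCl | intermediate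
27 | C4 aldehyde from 26 | O=C[C@@H]1OC(C)(C)O[C@H]1[C@H](C(=C)COCc1ccc(OC)cc1)[C@@H](O[Si](C)(C)C(C)(C)C)C/C(C)=C\[C@@H](OCc1ccc(OC)cc1)CCl | intermediate
28 | C4 secondary carbinol (C4 S, hydroxyl anti to O5; C15 methyl in place) | C[C@H](O)[C@@H]1OC(C)(C)O[C@H]1[C@H](C(=C)COCc1ccc(OC)cc1)[C@@H](O[Si](C)(C)C(C)(C)C)C/C(C)=C\[C@@H](OCc1ccc(OC)cc1)CCl | intermediate
29 | C4 thioacetate (C4 R, inverted) | C[C@@H](SC(C)=O)[C@@H]1OC(C)(C)O[C@H]1[C@H](C(=C)COCc1ccc(OC)cc1)[C@@H](O[Si](C)(C)C(C)(C)C)C/C(C)=C\[C@@H](OCc1ccc(OC)cc1)CCl | intermediate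
30 | C4 thiol (as caesium thiolate) from 29 | C[C@@H](S)[C@@H]1OC(C)(C)O[C@H]1[C@H](C(=C)COCc1ccc(OC)cc1)[C@@H](O[Si](C)(C)C(C)(C)C)C/C(C)=C\[C@@H](OCc1ccc(OC)cc1)CCl | intermediate (not isolated)
31 | eleven-membered cyclic sulfide (S between C3 and C4; C2 and C12 OPMB; C5/C6 acetonide; C8 OTBS; Z C1=C10) | C=C(COCc3ccc(OC)cc3)[C@@H]2[C@@H](O[Si](C)(C)C(C)(C)C)C/C(C)=C\[C@@H](OCc3ccc(OC)cc3)CS[C@H](C)[C@@H]1OC(C)(C)O[C@H]12 | intermediate
32 | eleven-membered cyclic sulfone (precursor of the key step) | C=C(COCc3ccc(OC)cc3)[C@@H]2[C@@H](O[Si](C)(C)C(C)(C)C)C/C(C)=C\[C@@H](OCc3ccc(OC)cc3)CS(=O)(=O)[C@H](C)[C@@H]1OC(C)(C)O[C@H]12 | intermediate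
33 | C3-bromo derivative of sulfone 32 | C=C(COCc3ccc(OC)cc3)[C@@H]2[C@@H](O[Si](C)(C)C(C)(C)C)C/C(C)=C\[C@@H](OCc3ccc(OC)cc3)C(Br)S(=O)(=O)[C@H](C)[C@@H]1OC(C)(C)O[C@H]12 | intermediate (not isolated)
34 | cis-fused episulfone (thiirane 1,1-dioxide across C3–C4) | C=C(COCc4ccc(OC)cc4)[C@@H]2[C@@H](O[Si](C)(C)C(C)(C)C)C/C(C)=C\[C@@H](OCc4ccc(OC)cc4)C3C(C)(S3(=O)=O)[C@@H]1OC(C)(C)O[C@H]12 | intermediate (not isolated)
35 | protected ten-membered triene (Z C1=C10, Z C3=C4, C11=C13; C2 and C12 OPMB; C5/C6 acetonide; C8 OTBS) | C=C(COCc3ccc(OC)cc3)[C@@H]2[C@@H](O[Si](C)(C)C(C)(C)C)C/C(C)=C\[C@@H](OCc3ccc(OC)cc3)/C=C(/C)[C@@H]1OC(C)(C)O[C@H]12 | intermediate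
36 | C8 alcohol from 35 | C=C(COCc3ccc(OC)cc3)[C@@H]2[C@@H](O)C/C(C)=C\[C@@H](OCc3ccc(OC)cc3)/C=C(/C)[C@@H]1OC(C)(C)O[C@H]12 | intermediate
37 | tiglic acid, (E)-2-methylbut-2-enoic acid | C/C=C(\C)C(=O)O | starting material
38 | mixed anhydride of tiglic acid with 2,4,6-trichlorobenzoic acid | C/C=C(\C)C(=O)OC(=O)c1c(Cl)cc(Cl)cc1Cl | intermediate (not isolated)
39 | C8 tiglate (C2 and C12 OPMB; C5/C6 acetonide) | C=C(COCc3ccc(OC)cc3)[C@@H]2[C@@H](OC(=O)/C(C)=C/C)C/C(C)=C\[C@@H](OCc3ccc(OC)cc3)/C=C(/C)[C@@H]1OC(C)(C)O[C@H]12 | intermediate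
40 | C2,C12-diol (C8 tiglate; C5/C6 acetonide) | C=C(CO)[C@@H]2[C@@H](OC(=O)/C(C)=C/C)C/C(C)=C\[C@@H](O)/C=C(/C)[C@@H]1OC(C)(C)O[C@H]12 | intermediate
41 | C2 ketone, C12 aldehyde (cross-conjugated Z,Z-dienone and 2-substituted acrolein) | C=C(C=O)[C@@H]2[C@@H](OC(=O)/C(C)=C/C)C/C(C)=C\C(=O)/C=C(/C)[C@@H]1OC(C)(C)O[C@H]12 | intermediate
42 | C2 ketone, C12 carboxylic acid | C=C(C(=O)O)[C@@H]2[C@@H](OC(=O)/C(C)=C/C)C/C(C)=C\C(=O)/C=C(/C)[C@@H]1OC(C)(C)O[C@H]12 | intermediate
43 | 5,6-dihydroxy C12 acid (acetonide removed) | C=C(C(=O)O)[C@@H]2[C@@H](OC(=O)/C(C)=C/C)C/C(C)=C\C(=O)/C=C(/C)[C@H](O)[C@H]2O | intermediate (not isolated)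
44 | CNP0230565.1: (5S,6S,7R,8S)-5-hydroxy-2-oxo-8-tigloyloxygermacra-1(10)Z,3Z,11(13)-trien-6,12-olide | C=C1C(=O)O[C@H]2[C@H]1[C@@H](OC(=O)/C(C)=C/C)C/C(C)=C\C(=O)/C=C(/C)[C@@H]2O | target

**Step count.** Total: 28 steps. Longest linear sequence: 24 steps (steps 1–9, then 14–28); the vinyl iodide branch (steps 10–13) joins at step 14.

**Steps most likely to fail**

Step 22 (ring contraction). The α-sulfonyl carbanions may undergo β-elimination of the C2 or C5 oxygen, or be brominated more than once, faster than the episulfone forms. Fallback, setting out from sulfone 32: halogenation and extrusion are separated. Kinetic deprotonation of the C3 methylene with LiN(SiMe3)2 in THF at −78 °C and a hexachloroethane quench would give the α-chloro sulfone F1. KOt-Bu in THF (−78 → 0 °C) would then effect the 1,3-elimination and SO2 loss of the stepwise Ramberg–Bäcklund reaction, which returns to triene 35.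

Step 20 (macrocyclisation). Intermolecular S-alkylation and disulfide formation may compete, because SN2 at the β-branched, β-oxygenated primary chloride is slow under high dilution. Fallback, setting out from carbinol 28: the roles of the two termini are reversed. KSAc with NaI in DMF at ordinary concentration would displace the chloride to give the C3 thioacetate F2, and MsCl/Et3N would give the C4 mesylate F3. Cs2CO3/MeOH under high dilution would then free the unhindered primary C3 thiolate, which closes the ring at C4 on the sulfonate with inversion. This is the same stereochemical sense as the Mitsunobu step, so cyclic sulfide 31 is reached.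

Step 28 (unmasking and lactonisation). Under aqueous acid the freed C5 hydroxyl may add across the ring to the C2 ketone and dehydrate, or acetonide hydrolysis may be too slow for the hydroxy dienone to survive. Fallback, setting out from tiglate 39: the order is changed so that acid is used before the dienone exists. Aqueous AcOH would remove the acetonide to give the C5,C6-diol F4, and DDQ would then give the tetraol F5. TEMPO/PhI(OAc)2 would oxidise the primary C12 alcohol through the lactol to the C2-hydroxy lactone F6 (oxidative lactonisation of a 1,4-diol). MnO2 would finally oxidise only the doubly allylic C2 carbinol and so reach target 44.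

**Further compounds**

F1 | step 22 | C3-chloro derivative of sulfone 32 (α-chloro sulfone) | C=C(COCc3ccc(OC)cc3)[C@@H]2[C@@H](O[Si](C)(C)C(C)(C)C)C/C(C)=C\[C@@H](OCc3ccc(OC)cc3)C(Cl)S(=O)(=O)[C@H](C)[C@@H]1OC(C)(C)O[C@H]12
F2 | step 20 | C3 thioacetate with free C4 carbinol | C[C@H](O)[C@@H]1OC(C)(C)O[C@H]1[C@H](C(=C)COCc1ccc(OC)cc1)[C@@H](O[Si](C)(C)C(C)(C)C)C/C(C)=C\[C@@H](OCc1ccc(OC)cc1)CSC(C)=O
F3 | step 20 | C4 methanesulfonate of F2 | C[C@H](OS(C)(=O)=O)[C@@H]1OC(C)(C)O[C@H]1[C@H](C(=C)COCc1ccc(OC)cc1)[C@@H](O[Si](C)(C)C(C)(C)C)C/C(C)=C\[C@@H](OCc1ccc(OC)cc1)CSC(C)=O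
F4 | step 28 | C5,C6-diol with C2 and C12 PMB ethers and C8 tiglate | C=C(COCc3ccc(OC)cc3)[C@@H]2[C@@H](OC(=O)/C(C)=C/C)C/C(C)=C\[C@@H](OCc3ccc(OC)cc3)/C=C(/C)[C@H](O)[C@H]2O
F5 | step 28 | C2,C5,C6,C12-tetraol C8 tiglate | C=C(CO)[C@@H]2[C@@H](OC(=O)/C(C)=C/C)C/C(C)=C\[C@@H](O)/C=C(/C)[C@H](O)[C@H]2O
F6 | step 28 | C2-hydroxy 6,12-lactone (C2 carbinol of the target) | C=C1C(=O)O[C@H]2[C@H]1[C@@H](OC(=O)/C(C)=C/C)C/C(C)=C\[C@@H](O)/C=C(/C)[C@@H]2O
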